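## Structural features

The target is a germacranolide: a ten-membered carbocycle (C1–C10) fused along C6–C7 to an α,β-unsaturated γ-lactone (oxygen on C6, C12 carbonyl, C7=C11), with C11 carrying the acetoxymethyl carbon C13. A trans-epoxide bridges C1 and C10 (C14 methyl on C10). An E-trisubstituted alkene C4=C5 (C15 methyl on C4) lies between two allylic oxygen-bearing stereocentres, C3 (acetate, S) and C6 (lactone oxygen, R). C1 and C10 (both R) are contiguous and 1,3-related to C3 through C2. The fragile elements are the epoxide (transannular opening by C4=C5 under acid), the hydrogen on C6 (allylic and γ to the lactone carbonyl), the primary allylic acetate at C13, and, in every diene precursor, the 3-oxygenated cyclodeca-1,5-diene (Cope rearrangement, oxy-Cope as a C3 alkoxide, acid-induced transannular cyclisation). The real difficulty is closing a ten-membered ring that holds an E-trisubstituted alkene while fixing the 1,4-relationship of C3 and C6 across it. The key step exploits the fact that C3 is a carbinol on the methyl-bearing carbon C4 of E-C4=C5: that is the pattern left when an aldehyde carbon (C3) and a hydrogen add to the same side of a C4≡C5 methyl alkyne. The butenolide ring is left out of that step; C7 is carried as a masked ketone beside the C6 oxygen and the lactone is annulated afterwards.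

## Logic of the disconnections

29 to 28: the two C–O bonds of the oxirane are cut. The epoxide is the most acid-labile group and is best made last. The cut removes two stereocentres. The forward step must pick C1=C10 over C4=C5 and C7=C11 and must attack the outer face of the conformer that holds C14 and C15 on the same side.

28 to 27 to 26: the two acetyl C–O bonds are cut, then both O–Si bonds. An acetate on C13 would be expelled from a phosphonate anion, and the C3 oxygen leaves the key step as a silyl ether, so both oxygens are carried as silyl ethers and exchanged together. The forward desilylation must use acidic fluoride: a free C3 alkoxide invites oxy-Cope rearrangement and base endangers the C6 hydrogen.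

26 to 20 and 24: C7=C11 and O6–C12 are cut. Esterification and intramolecular Horner–Wadsworth–Emmons olefination bring C11, C12 and C13 in one reagent and turn the bicyclic lactone into a monocyclic α-hydroxy ketone. The base must be mild enough to leave C6 (α to the ketone and allylic) untouched, and olefination must outrun loss of silyloxide from the phosphonate anion.

24 to 22 to 21: the C11–C12 bond is cut (carboxylation of a phosphonate anion), then the O–Si bond. This leads to a catalogue hydroxyethyl phosphonate. The anion must be kept cold.

20 to 19: the C7 ketone and the C6 hydroxyl are masked. A free ketone during ring closure would make the propargylic, oxygenated C6 hydrogen labile, and C6–O must stay distinguishable from C3–O. A dimethyl ketal and a triethylsilyl ether are chosen so that one mild aqueous acid treatment releases both. A dioxolane next to an oxygenated carbon would need acid that the 1,5-diene is unlikely to survive.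

19 to 18: C3–C4 is cut and the C5 hydrogen removed, giving an aldehyde and a methyl alkyne. This one cut removes the ring, the E-alkene and the C3 stereocentre. The forward step must bond at C4 and not C5, close in the endocyclic mode, avoid oligomers, and choose the correct aldehyde face.

18 to 17 to 16 to 15: the aldehyde is traced to a PMB-protected primary alcohol and the ketal to a dithiane. The β,γ-unsaturated aldehyde must be made last, and sulfur must be gone before nickel is used. The exchange must spare the silyl ether and the PMB group.

15 to 14 to 13 to 12 to 9 and 10: the C6 stereocentre is traced to an ynone and the C6–C7 bond is cut. A C7 acyl-anion equivalent adding to a C6 aldehyde gives the 1,2-dioxygenation with C7 already masked. In the ynone the quaternary dithiane and the linear alkyne differ strongly in size, which suits reagent-controlled reduction.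

9 to 8 to 7 to 4 and 5: the C8–C9 bond is cut in the sense of a Johnson–Claisen rearrangement. This sets the E-C1=C10 alkene through a chair transition state. A cyclopropylcarbinol ring opening would reach the same homoallylic pattern in fewer operations, but it gives trisubstituted alkenes as E/Z mixtures under strongly acidic conditions, so the sigmatropic route is preferred.

4 to 2 and 3, 2 to 1: the C1–C10 bond is cut (Grignard addition to an aldehyde). The carbinol centre formed is destroyed in the rearrangement and needs no control.

## Other disconnections considered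

Alternative 1: The cut removes C4 from between C3 and C5, tracing the ten-membered ring to a nine-membered cycloalkene plus dibromocarbene, and also cuts C3–O. In the forward key step AgOAc in AcOH pulls the exo bromide from the cis-fused dibromocyclopropane A1. The C3–C5 bond opens in the disrotatory sense that turns the ring residues outward, acetate is captured at C3, and the ring grows to bromoalkene A2. A2 is ring-trans; by the sequence rule it is Z, because bromine outranks C3.
- In favour: it is a ring expansion, not an end-to-end closure. The C3 acetate is installed by the key step itself, with its configuration relayed stereospecifically from the cyclopropane. On C3 control, and on needing no silyl-to-acetate exchange, it is the better of the two plans.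
- Against: the nine-membered Z-cycloalkene carrying the butenolide and the masked diol is about as hard to make as the ten-membered ring, so the medium-ring problem is moved, not solved. The face of carbene addition relative to C6 must be controlled. Acetonide and butenolide must survive a silver salt in acetic acid. A2 still needs bromine-to-methyl coupling at C4 and a multi-operation diol-to-epoxide sequence with inversion at C1.
- Comparison: both plans make E-C4=C5 and C3 in one step. The electrocyclic opening is stereospecific where the nickel closure relies on conformational induction. In step count the chosen plan is ahead, since its alkyne already carries C15 and its epoxide comes in one step.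

Alternative 2: The cut is C7–C8. In the forward key step 9-BBN adds to the terminal C8=C9 alkene of seco-triflate A3 with boron on C8, and PdCl2(dppf) with aqueous K3PO4 couples the borane with the C7 enol triflate to give A4.
- In favour: C3, C6 and the butenolide are in place before closure, so no stereocentre is made in the ring-forming step; on C3 this is better than the chosen plan. A4 is three operations from the target, the same distance as 26, so the endgames are equal.
- Against: C3 needs a separate enantioselective step in the acyclic series. The tetronate triflate and the C6 hydrogen face aqueous base with heating (triflate hydrolysis, epimerisation). The borane must form on the terminal alkene of a conjugated diene in the presence of two other alkenes. Alkyl–alkenyl Suzuki closure of a ten-membered ring leaves room for β-hydride elimination at divalent palladium.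
- Comparison: it closes an unstrained single bond remote from the stereocentres, where the chosen plan makes an alkene and a stereocentre. It is more convergent, but needs more steps before ring closure; the totals are similar.

Alternative 3: The cut is seen backwards as joining C5 to C10, tracing the ten-membered ring to a decalin. In the forward key step, ultraviolet irradiation at low temperature opens the C5–C10 bond of the trans-fused acetoxydiene A5 in a conrotatory six-electron ring opening to tetraene A6. A6 is 1(10)E and 4E with a ring-cis C2=C3; that bond is formally E by the sequence rule, because the acetoxy oxygen outranks C4.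
- In favour: no ring closure at all. The ring carbons, the C6 configuration and the lactone come from santonin. On medium-ring formation, and on C6 needing no asymmetric reagent, it is better than the chosen plan. Both ring alkene geometries follow from orbital symmetry.
- Against: the opening is a photoequilibrium with thermal reversal, so the triene must be intercepted cold. A6 holds C3 as an enol acetate with an extra C2=C3 bond, so C3 would have to come from chemo- and face-selective reduction of one alkene of a strained conjugated triene, for which there is no reliable method. Santonin's saturated methyl lactone must be reworked into the 7(11)-ene with oxygen on C13.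
- Comparison: it solves the ring but not C3. The pericyclic step is clean but reversible. The ring arrives early, but the functional-group corrections would outnumber the steps of the chosen route.

Key step: step 13

Remark: atoms carry germacrane numbers (C1–C15) and compounds plain numbers; 1, 3, 5, 10 and 21 are taken as catalogue chemicals; the CBS step assumes that the linear propynyl group behaves as the smaller ketone substituent.

## Steps

Step 1
Reactants: 1 3-[(4-methoxybenzyl)oxy]propan-1-ol
Product: 2 3-[(4-methoxybenzyl)oxy]propanal
Conditions: TEMPO (cat.), PhI(OAc)2, CH2Cl2, rt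
Reagents that add atoms: none
Why: Nitroxyl-catalysed oxidation of a primary alcohol stops at the aldehyde and leaves the PMB ether alone.

Step 2
Reactants: 2 3-[(4-methoxybenzyl)oxy]propanal; 3 isopropenylmagnesium bromide
Product: 4 5-[(4-methoxybenzyl)oxy]-2-methylpent-1-en-3-ol (racemic)
Conditions: THF, −78 → 0 °C; then H2O
Reagents that add atoms: none
Why: Grignard addition to an aldehyde forms C1–C10; the carbinol centre is consumed in step 3, so no control is needed.

Step 3
Reactants: 4 5-[(4-methoxybenzyl)oxy]-2-methylpent-1-en-3-ol; 5 triethyl orthoacetate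
Product: 7 ethyl (4E)-7-[(4-methoxybenzyl)oxy]-4-methylhept-4-enoate, via ketene acetal 6 (not isolated)
Conditions: EtCO2H (cat.), neat 5, 135–140 °C, EtOH distilled off
Reagents that add atoms: none
Why: Johnson–Claisen rearrangement forms C8–C9; the chair transition state with the CH2CH2OPMB group equatorial (the axial ethoxy group penalises the alternative) should give the E-C1=C10 alkene with high selectivity.

Step 4
Reactants: 7 ethyl (4E)-7-[(4-methoxybenzyl)oxy]-4-methylhept-4-enoate
Product: 8 (4E)-7-[(4-methoxybenzyl)oxy]-4-methylhept-4-enal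
Conditions: iBu2AlH, CH2Cl2, −78 °C; then MeOH, aq. potassium sodium tartrate
Reagents that add atoms: none
Why: Partial reduction of an ester at low temperature stops at the aldehyde because the tetrahedral aluminium alkoxide is stable until work-up.

Step 5
Reactants: 8 (4E)-7-[(4-methoxybenzyl)oxy]-4-methylhept-4-enal
Product: 9 2-{(3E)-6-[(4-methoxybenzyl)oxy]-3-methylhex-3-en-1-yl}-1,3-dithiane
Conditions: HS(CH2)3SH, BF3·OEt2 (cat.), CH2Cl2, −40 → −20 °C
Reagents that add atoms: propane-1,3-dithiol SCCCS
Why: Lewis-acid-catalysed thioacetalisation of an aldehyde is fast at low temperature, where a catalytic amount of BF3·OEt2 should not cleave the PMB ether; C7 becomes an acyl-anion equivalent.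

Step 6
Reactants: 9 2-{(3E)-6-[(4-methoxybenzyl)oxy]-3-methylhex-3-en-1-yl}-1,3-dithiane; 10 but-2-ynal
Product: 12 1-(2-{(3E)-6-[(4-methoxybenzyl)oxy]-3-methylhex-3-en-1-yl}-1,3-dithian-2-yl)but-2-yn-1-ol (racemic), via lithiodithiane 11 (not isolated)
Conditions: n-BuLi, THF, −30 °C; then 10, −78 °C; then H2O
Reagents that add atoms: none
Why: Corey–Seebach umpolung: the 2-lithio-1,3-dithiane adds 1,2 to the ynal in THF without polar additives and forms C6–C7 with C7 already masked.

Step 7
Reactants: 12 1-(2-{(3E)-6-[(4-methoxybenzyl)oxy]-3-methylhex-3-en-1-yl}-1,3-dithian-2-yl)but-2-yn-1-ol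
Product: 13 1-(2-{(3E)-6-[(4-methoxybenzyl)oxy]-3-methylhex-3-en-1-yl}-1,3-dithian-2-yl)but-2-yn-1-one
Conditions: (COCl)2, DMSO, CH2Cl2, −78 °C; Et3N, −78 → −40 °C
Reagents that add atoms: none
Why: Swern oxidation converts the propargylic alcohol to the ynone without oxidising the thioketal sulfur; the cold quench keeps amine from adding to the ynone.

Step 8
Reactants: 13 1-(2-{(3E)-6-[(4-methoxybenzyl)oxy]-3-methylhex-3-en-1-yl}-1,3-dithian-2-yl)but-2-yn-1-one
Product: 14 (1R)-1-(2-{(3E)-6-[(4-methoxybenzyl)oxy]-3-methylhex-3-en-1-yl}-1,3-dithian-2-yl)but-2-yn-1-ol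
Conditions: (S)-2-methyl-CBS-oxazaborolidine (0.5 equiv), catecholborane, toluene, −78 → −40 °C
Reagents that add atoms: none
Why: CBS reduction sets C6: the oxazaborolidine–borane complex binds the carbonyl oxygen anti to the quaternary dithianyl group (large) and delivers hydride to the face that gives the R carbinol, the propynyl group acting as the small substituent; catecholborane does not hydroborate the alkene at this temperature.

Step 9
Reactants: 14 (1R)-1-(2-{(3E)-6-[(4-methoxybenzyl)oxy]-3-methylhex-3-en-1-yl}-1,3-dithian-2-yl)but-2-yn-1-ol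
Product: 15 triethylsilyl ether of 14
Conditions: Et3SiOTf, 2,6-lutidine, CH2Cl2, −78 → 0 °C
Reagents that add atoms: triethylsilyl trifluoromethanesulfonate CC[Si](CC)(CC)OS(=O)(=O)C(F)(F)F
Why: Silyl triflate with a hindered base silylates the neopentyl-like secondary alcohol; the TES group is chosen because it can later be removed in the presence of a triisopropylsilyl ether.

Step 10
Reactants: 15 triethylsilyl ether of 14
Product: 16 1-methoxy-4-({[(3E,8R)-7,7-dimethoxy-4-methyl-8-(triethylsilyloxy)undec-3-en-9-yn-1-yl]oxy}methyl)benzene
Conditions: PhI(OCOCF3)2, NaHCO3, MeOH/CH2Cl2, −20 → 0 °C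
Reagents that add atoms: methanol CO
Why: Hypervalent-iodine oxidation of the dithiane sulfur gives a thionium ion that methanol traps twice, exchanging the thioketal directly for the dimethyl ketal without passing through the base-sensitive propargylic ketone; solid bicarbonate takes up the liberated acid so the TES ether survives.

Step 11
Reactants: 16 1-methoxy-4-({[(3E,8R)-7,7-dimethoxy-4-methyl-8-(triethylsilyloxy)undec-3-en-9-yn-1-yl]oxy}methyl)benzene
Product: 17 (3E,8R)-7,7-dimethoxy-4-methyl-8-(triethylsilyloxy)undec-3-en-9-yn-1-ol
Conditions: DDQ, CH2Cl2/pH 7 buffer, 0 °C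
Reagents that add atoms: none
Why: Oxidative cleavage of the PMB ether proceeds under buffered conditions in which the silyl ether, ketal, alkyne and alkene are inert.

Step 12
Reactants: 17 (3E,8R)-7,7-dimethoxy-4-methyl-8-(triethylsilyloxy)undec-3-en-9-yn-1-ol
Product: 18 (3E,8R)-7,7-dimethoxy-4-methyl-8-(triethylsilyloxy)undec-3-en-9-ynal (acyclic ynal: C3 aldehyde, E-C1=C10, C7 dimethyl ketal, C6–OTES, C4≡C5 methyl alkyne)
Conditions: Dess–Martin periodinane, NaHCO3, CH2Cl2, 0 °C
Reagents that add atoms: none
Why: Buffered Dess–Martin oxidation gives the β,γ-unsaturated aldehyde without acid or base that would move the alkene into conjugation; 18 is used at once.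

Step 13
Reactants: 18 (3E,8R)-7,7-dimethoxy-4-methyl-8-(triethylsilyloxy)undec-3-en-9-ynal
Product: 19 (3S,6R)-7,7-dimethoxy-6-(triethylsilyloxy)-3-(triisopropylsilyloxy)-11,12,13-trinorgermacra-1(10)E,4E-diene (ten-membered E,E-diene)
Conditions: Ni(cod)2 (20 mol%), IMes (20 mol%), iPr3SiH, THF, 0.003 M by slow addition of 18, 25–45 °C
Reagents that add atoms: triisopropylsilane CC(C)[SiH](C(C)C)C(C)C
Why: Zerovalent nickel bearing one IMes ligand binds the aldehyde and the alkyne of 18 and couples them oxidatively to a five-membered oxanickelacycle in which C3 is bonded to C4 and nickel to C5 and O3. σ-Bond metathesis of the Ni–O bond with the silane, then C–H reductive elimination, releases the silyl ether with hydrogen on C5 cis to C3, which fixes E-C4=C5 (C3 trans to C6). The closest known reaction is the nickel–carbene–silane reductive coupling of aldehydes with alkynes, including ynal macrocyclisations to endocyclic E-allylic silyl ethers; a ten-membered ring is at the small end of that range. The ring closes in the endocyclic mode (both alkyne carbons in the ring, through a bridged bicyclic nickelacycle); the exocyclic mode would give a nine-membered ring with an ethylidene group. Regioselectivity rests on the small carbene, which lets the branched, quaternary-flanked C6 terminus sit next to nickel and sends the aldehyde to the methyl-bearing C4. C3 is controlled by C6: O3 lies in the nickelacycle plane, so its configuration follows from the face over which the tether from C6 to C2 passes, and the rotamer with the C6–O bond in that plane anti to nickel (silyloxy group turned away from the carbene) leads to 3S. The rotamer with H6 in the plane, which allylic strain would favour in a late transition state, leads to the 3-epimer, so this is the least secure element. The ketal, silyl ether and C1=C10 are spectators; high dilution suppresses oligomers, the isolated carbene avoids base that would isomerise the aldehyde, and the temperature is kept low because 19 is a Cope-prone 3-oxy-1,5-diene.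

Step 14
Reactants: 19 (3S,6R)-7,7-dimethoxy-6-(triethylsilyloxy)-3-(triisopropylsilyloxy)-11,12,13-trinorgermacra-1(10)E,4E-diene
Product: 20 (3S,6R)-6-hydroxy-3-(triisopropylsilyloxy)-11,12,13-trinorgermacra-1(10)E,4E-dien-7-one
Conditions: AcOH/THF/H2O (3:1:1), 25–35 °C
Reagents that add atoms: water O
Why: Mild aqueous acid removes the TES ether and hydrolyses the acyclic dimethyl ketal (far more labile than a dioxolane) while the triisopropylsilyl ether and the trisubstituted alkenes should survive; 20 is carried on without storage.

Step 15
Reactants: 21 diethyl (2-hydroxyethyl)phosphonate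
Product: 22 diethyl {2-[(tert-butyldimethylsilyl)oxy]ethyl}phosphonate
Conditions: t-BuMe2SiCl, imidazole, DMF, rt
Reagents that add atoms: tert-butyldimethylsilyl chloride CC(C)(C)[Si](C)(C)Cl
Why: Standard silylation of a primary alcohol.

Step 16
Reactants: 22 diethyl {2-[(tert-butyldimethylsilyl)oxy]ethyl}phosphonate
Product: 24 3-[(tert-butyldimethylsilyl)oxy]-2-(diethoxyphosphoryl)propanoic acid (racemic), via lithiated phosphonate 23 (not isolated)
Conditions: LiN(iPr)2 (2 equiv), THF, −78 °C; CO2, −78 °C; cold dilute HCl to pH 3
Reagents that add atoms: carbon dioxide O=C=O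
Why: Carboxylation of an α-lithio phosphonate is the standard route to 2-phosphonoalkanoic acids; at −78 °C carboxylation should outrun loss of silyloxide, and the second equivalent of base covers the more acidic product.

Step 17
Reactants: 20 (3S,6R)-6-hydroxy-3-(triisopropylsilyloxy)-11,12,13-trinorgermacra-1(10)E,4E-dien-7-one; 24 3-[(tert-butyldimethylsilyl)oxy]-2-(diethoxyphosphoryl)propanoic acid
Product: 26 (3S,6R)-13-(tert-butyldimethylsilyloxy)-3-(triisopropylsilyloxy)germacra-1(10)E,4E,7(11)-trien-12,6-olide, via phosphonoester 25 (not isolated)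
Conditions: iPrN=C=NiPr, DMAP (cat.), CH2Cl2, 0 °C; then LiCl, iPr2NEt, MeCN, rt
Reagents that add atoms: none
Why: Carbodiimide esterification of the C6 hydroxyl, then intramolecular Horner–Wadsworth–Emmons olefination of the C7 ketone under lithium-salt/amine conditions, closes the five-membered lactone with C7=C11; the weak base is meant to spare C6 and to let ring closure outrun β-elimination of silyloxide.

Step 18
Reactants: 26 (3S,6R)-13-(tert-butyldimethylsilyloxy)-3-(triisopropylsilyloxy)germacra-1(10)E,4E,7(11)-trien-12,6-olide
Product: 27 (3S,6R)-3,13-dihydroxygermacra-1(10)E,4E,7(11)-trien-12,6-olide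
Conditions: HF·pyridine, pyridine, THF, 0 °C → rt
Reagents that add atoms: none
Why: Buffered acidic fluoride cleaves both silyl ethers without generating a free C3 alkoxide (oxy-Cope) or a basic medium at the C6 hydrogen.

Step 19
Reactants: 27 (3S,6R)-3,13-dihydroxygermacra-1(10)E,4E,7(11)-trien-12,6-olide
Product: 28 (3S,6R)-3,13-diacetoxygermacra-1(10)E,4E,7(11)-trien-12,6-olide
Conditions: Ac2O, pyridine, DMAP (cat.), CH2Cl2, 0 °C
Reagents that add atoms: acetic anhydride CC(=O)OC(C)=O
Why: Nucleophile-catalysed acetylation of a primary and a secondary allylic alcohol with retention at C3.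

Step 20
Reactants: 28 (3S,6R)-3,13-diacetoxygermacra-1(10)E,4E,7(11)-trien-12,6-olide
Product: 29 (1R,3S,6R,10R)-3,13-diacetoxy-1,10-epoxygermacra-4E,7(11)-dien-12,6-olide (CNP0294733.1)
Conditions: mCPBA, NaHCO3, CH2Cl2, −20 → 0 °C
Reagents that add atoms: 3-chloroperoxybenzoic acid OOC(=O)c1cccc(Cl)c1
Why: Prilezhaev epoxidation picks the electron-rich C1=C10 (C4=C5 is deactivated by two allylic oxygens, C7=C11 by conjugation) and adds stereospecifically to the E-alkene to give the trans-epoxide; attack on the outer face of the conformer with C14 and C15 syn (the one free of allylic strain between C15 and O6) should give 1R,10R, and the buffer and the deactivated C4=C5 guard against transannular opening.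

## Compound list

1 | 3-[(4-methoxybenzyl)oxy]propan-1-ol | COc1ccc(COCCCO)cc1 | starting material
2 | 3-[(4-methoxybenzyl)oxy]propanal | COc1ccc(COCCC=O)cc1 | intermediate
3 | isopropenylmagnesium bromide | CC(=C)[Mg]Br | starting material
4 | 5-[(4-methoxybenzyl)oxy]-2-methylpent-1-en-3-ol (racemic) | CC(=C)C(O)CCOCc1ccc(OC)cc1 | intermediate
5 | triethyl orthoacetate | CCOC(C)(OCC)OCC | starting material
6 | 1-ethoxyethenyl ether of 4 (ketene acetal) | C=C(OCC)OC(CCOCc1ccc(OC)cc1)C(C)=C | intermediate (not isolated)
7 | ethyl (4E)-7-[(4-methoxybenzyl)oxy]-4-methylhept-4-enoate | CCOC(=O)CC/C(C)=C/CCOCc1ccc(OC)cc1 | intermediate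
8 | (4E)-7-[(4-methoxybenzyl)oxy]-4-methylhept-4-enal | O=CCC/C(C)=C/CCOCc1ccc(OC)cc1 | intermediate
9 | 2-{(3E)-6-[(4-methoxybenzyl)oxy]-3-methylhex-3-en-1-yl}-1,3-dithiane | S1CCCSC1CC/C(C)=C/CCOCc2ccc(OC)cc2 | intermediate
10 | but-2-ynal | CC#CC=O | starting material
11 | 2-lithio derivative of 9 | [Li]C1(CC/C(C)=C/CCOCc2ccc(OC)cc2)SCCCS1 | intermediate (not isolated)
12 | 1-(2-{(3E)-6-[(4-methoxybenzyl)oxy]-3-methylhex-3-en-1-yl}-1,3-dithian-2-yl)but-2-yn-1-ol (racemic) | CC#CC(O)C1(CC/C(C)=C/CCOCc2ccc(OC)cc2)SCCCS1 | intermediate
13 | 1-(2-{(3E)-6-[(4-methoxybenzyl)oxy]-3-methylhex-3-en-1-yl}-1,3-dithian-2-yl)but-2-yn-1-one | CC#CC(=O)C1(CC/C(C)=C/CCOCc2ccc(OC)cc2)SCCCS1 | intermediate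
14 | (1R)-1-(2-{(3E)-6-[(4-methoxybenzyl)oxy]-3-methylhex-3-en-1-yl}-1,3-dithian-2-yl)but-2-yn-1-ol | CC#C[C@@H](O)C1(CC/C(C)=C/CCOCc2ccc(OC)cc2)SCCCS1 | intermediate
15 | triethylsilyl ether of 14 | CC#C[C@@H](O[Si](CC)(CC)CC)C1(CC/C(C)=C/CCOCc2ccc(OC)cc2)SCCCS1 | intermediate
16 | 1-methoxy-4-({[(3E,8R)-7,7-dimethoxy-4-methyl-8-(triethylsilyloxy)undec-3-en-9-yn-1-yl]oxy}methyl)benzene | CC#C[C@@H](O[Si](CC)(CC)CC)C(OC)(OC)CC/C(C)=C/CCOCc1ccc(OC)cc1 | intermediate
17 | (3E,8R)-7,7-dimethoxy-4-methyl-8-(triethylsilyloxy)undec-3-en-9-yn-1-ol | CC#C[C@@H](O[Si](CC)(CC)CC)C(OC)(OC)CC/C(C)=C/CCO | intermediate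
18 | (3E,8R)-7,7-dimethoxy-4-methyl-8-(triethylsilyloxy)undec-3-en-9-ynal | CC#C[C@@H](O[Si](CC)(CC)CC)C(OC)(OC)CC/C(C)=C/CC=O | intermediate
19 | (3S,6R)-7,7-dimethoxy-6-(triethylsilyloxy)-3-(triisopropylsilyloxy)-11,12,13-trinorgermacra-1(10)E,4E-diene | C1/C=C(C)/CCC(OC)(OC)[C@H](O[Si](CC)(CC)CC)/C=C(C)/[C@H]1O[Si](C(C)C)(C(C)C)C(C)C | intermediate
20 | (3S,6R)-6-hydroxy-3-(triisopropylsilyloxy)-11,12,13-trinorgermacra-1(10)E,4E-dien-7-one | C1/C=C(C)/CCC(=O)[C@H](O)/C=C(C)/[C@H]1O[Si](C(C)C)(C(C)C)C(C)C | intermediate
21 | diethyl (2-hydroxyethyl)phosphonate | CCOP(=O)(CCO)OCC | starting material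
22 | diethyl {2-[(tert-butyldimethylsilyl)oxy]ethyl}phosphonate | CCOP(=O)(CCO[Si](C)(C)C(C)(C)C)OCC | intermediate
23 | α-lithio derivative of 22 | CCOP(=O)(OCC)C([Li])CO[Si](C)(C)C(C)(C)C | intermediate (not isolated)
24 | 3-[(tert-butyldimethylsilyl)oxy]-2-(diethoxyphosphoryl)propanoic acid (racemic) | CCOP(=O)(OCC)C(CO[Si](C)(C)C(C)(C)C)C(=O)O | intermediate
25 | C6 ester of 20 with 24 (epimers at the phosphonate carbon) | C1/C=C(C)/CCC(=O)[C@H](OC(=O)C(CO[Si](C)(C)C(C)(C)C)P(=O)(OCC)OCC)/C=C(C)/[C@H]1O[Si](C(C)C)(C(C)C)C(C)C | intermediate (not isolated)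
26 | (3S,6R)-13-(tert-butyldimethylsilyloxy)-3-(triisopropylsilyloxy)germacra-1(10)E,4E,7(11)-trien-12,6-olide | CC(C)(C)[Si](C)(C)OCC1=C2CC/C(C)=C/C[C@H](O[Si](C(C)C)(C(C)C)C(C)C)/C(C)=C/[C@H]2OC1=O | intermediate
27 | (3S,6R)-3,13-dihydroxygermacra-1(10)E,4E,7(11)-trien-12,6-olide | OCC1=C2CC/C(C)=C/C[C@H](O)/C(C)=C/[C@H]2OC1=O | intermediate
28 | (3S,6R)-3,13-diacetoxygermacra-1(10)E,4E,7(11)-trien-12,6-olide | CC(=O)OCC1=C2CC/C(C)=C/C[C@H](OC(C)=O)/C(C)=C/[C@H]2OC1=O | intermediate
29 | (1R,3S,6R,10R)-3,13-diacetoxy-1,10-epoxygermacra-4E,7(11)-dien-12,6-olide (CNP0294733.1) | CC(=O)OCC1=C2CC[C@@]3(C)O[C@@H]3C[C@H](OC(C)=O)/C(C)=C/[C@H]2OC1=O | target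

## Step count and least certain steps

Total: 20 steps. Longest linear sequence: 18 steps (1 to 29 through steps 1–14 and 17–20); steps 15 and 16 form the side branch to 24.

Step 13 (key step). Two processes are most likely to fail. The first is closure in the exocyclic mode or oligomerisation, because the endocyclic ten-membered nickelacycle holding an E-alkene is strained. The second is facial selectivity at C3 opposite to that needed, because allylic strain in a late transition state favours the C6 rotamer that leads to the 3-epimer. Fallback: a Nozaki–Hiyama–Kishi closure of the same C3–C4 bond, setting out from 17 and returning at 19. Hydrostannation of 17 (Bu3SnH, PdCl2(PPh3)2) should place tin on the less hindered, methyl-bearing C4 by syn addition to give vinylstannane F1. Iodine exchanges tin with retention to give vinyl iodide F2, and Dess–Martin oxidation gives iodo aldehyde F3. Divalent chromium (CrCl2 with catalytic NiCl2, DMSO/THF, high dilution) closes the ring to the free C3 alcohol, which tolerates the ketal and silyl ether and does not pass through a planar nickelacycle. If this gives macrocyclic alcohol F4 (3S), silylation with iPr3SiOTf/2,6-lutidine gives 19. If it gives the 3-epimer F5, a Mitsunobu reaction with 4-nitrobenzoic acid inverts C3 to nitrobenzoate F6, and methanolysis (K2CO3, MeOH) returns F4.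

Step 10. The exchange may fail through loss of the TES group to the liberated trifluoroacetic acid, through capture of the thionium ion by traces of water (giving the base-sensitive propargylic ketone), or through oxidation of the electron-rich PMB ring. Fallback: change the order and the way C6 is set, setting out from 13 and returning at 16. The same iodine reagent in methanol converts the ynone, which has no silyl ether and no stereocentre, to ketal ynone F7. Noyori transfer hydrogenation with RuCl[(S,S)-TsDPEN](p-cymene) in iPrOH, possible now that sulfur is gone, should give ketal alcohol F8 (6R, the alkyne taking the place of the aryl group in the usual model). Silylation with Et3SiOTf gives 16.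

Step 14. Hydrolysis of the ketal next to an oxygenated carbon may be slow, and forcing it with stronger acid risks transannular cyclisation of the 1,5-diene or ketol transposition towards the conjugated C6 ketone. Fallback: carry C7 through the ring closure at the alcohol level and release the ketone by oxidation, setting out from 15 and returning at 20. PhI(OCOCF3)2 in buffered aqueous MeCN gives ketone F9, which is reduced at once (NaBH4, CeCl3, −78 °C) to alcohol F10 (either C7 epimer serves) and acetylated to acetate F11. The conditions of steps 11 to 13 then give alcohol F12, ynal F13 and macrocyclic acetate F14. iBu2AlH at −78 °C removes the acetate without silyl migration to give macrocyclic alcohol F15, Dess–Martin oxidation gives silyloxy ketone F16, and HF·pyridine/pyridine removes the TES group to give 20.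

Step 20. Facial selectivity may be poor if the conformer with C14 anti to C15 is populated, and the epoxide may open transannularly if acid is not excluded. Fallback: replace substrate control by reagent control, from 28 directly to 29. A Shi epoxidation (fructose-derived ketone catalyst of the appropriate enantiomeric series, KHSO5, K2CO3, MeCN/dimethoxymethane/aqueous buffer, 0 °C) can select one face of the E-trisubstituted C1=C10 under Curtin–Hammett conditions and works without acid. It makes no new compound.

## Further compounds

F1 | step 13 | (3E,8R,9E)-7,7-dimethoxy-4-methyl-10-(tributylstannyl)-8-(triethylsilyloxy)undeca-3,9-dien-1-ol | CCCC[Sn](CCCC)(CCCC)/C(C)=C/[C@@H](O[Si](CC)(CC)CC)C(OC)(OC)CC/C(C)=C/CCO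
F2 | step 13 | (3E,8R,9E)-10-iodo-7,7-dimethoxy-4-methyl-8-(triethylsilyloxy)undeca-3,9-dien-1-ol | I/C(C)=C/[C@@H](O[Si](CC)(CC)CC)C(OC)(OC)CC/C(C)=C/CCO
F3 | step 13 | (3E,8R,9E)-10-iodo-7,7-dimethoxy-4-methyl-8-(triethylsilyloxy)undeca-3,9-dienal | I/C(C)=C/[C@@H](O[Si](CC)(CC)CC)C(OC)(OC)CC/C(C)=C/CC=O
F4 | step 13 | (3S,6R)-7,7-dimethoxy-6-(triethylsilyloxy)-11,12,13-trinorgermacra-1(10)E,4E-dien-3-ol | C1/C=C(C)/CCC(OC)(OC)[C@H](O[Si](CC)(CC)CC)/C=C(C)/[C@H]1O
F5 | step 13 | (3R,6R)-7,7-dimethoxy-6-(triethylsilyloxy)-11,12,13-trinorgermacra-1(10)E,4E-dien-3-ol | C1/C=C(C)/CCC(OC)(OC)[C@H](O[Si](CC)(CC)CC)/C=C(C)/[C@@H]1O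
F6 | step 13 | 4-nitrobenzoate of F4 (3S) | C1/C=C(C)/CCC(OC)(OC)[C@H](O[Si](CC)(CC)CC)/C=C(C)/[C@H]1OC(=O)c2ccc(cc2)[N+](=O)[O-]
F7 | step 10 | (8E)-5,5-dimethoxy-11-[(4-methoxybenzyl)oxy]-8-methylundec-8-en-2-yn-4-one | CC#CC(=O)C(OC)(OC)CC/C(C)=C/CCOCc1ccc(OC)cc1
F8 | step 10 | (4R,8E)-5,5-dimethoxy-11-[(4-methoxybenzyl)oxy]-8-methylundec-8-en-2-yn-4-ol | CC#C[C@@H](O)C(OC)(OC)CC/C(C)=C/CCOCc1ccc(OC)cc1
F9 | step 14 | (4R,8E)-11-[(4-methoxybenzyl)oxy]-8-methyl-4-(triethylsilyloxy)undec-8-en-2-yn-5-one | CC#C[C@@H](O[Si](CC)(CC)CC)C(=O)CC/C(C)=C/CCOCc1ccc(OC)cc1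
F10 | step 14 | (4R,8E)-11-[(4-methoxybenzyl)oxy]-8-methyl-4-(triethylsilyloxy)undec-8-en-2-yn-5-ol (either C5 epimer) | CC#C[C@@H](O[Si](CC)(CC)CC)C(O)CC/C(C)=C/CCOCc1ccc(OC)cc1
F11 | step 14 | acetate of F10 | CC#C[C@@H](O[Si](CC)(CC)CC)C(OC(C)=O)CC/C(C)=C/CCOCc1ccc(OC)cc1
F12 | step 14 | (3E,8R)-7-acetoxy-4-methyl-8-(triethylsilyloxy)undec-3-en-9-yn-1-ol | CC#C[C@@H](O[Si](CC)(CC)CC)C(OC(C)=O)CC/C(C)=C/CCO
F13 | step 14 | (3E,8R)-7-acetoxy-4-methyl-8-(triethylsilyloxy)undec-3-en-9-ynal | CC#C[C@@H](O[Si](CC)(CC)CC)C(OC(C)=O)CC/C(C)=C/CC=O
F14 | step 14 | (3S,6R)-7-acetoxy-6-(triethylsilyloxy)-3-(triisopropylsilyloxy)-11,12,13-trinorgermacra-1(10)E,4E-diene | C1/C=C(C)/CCC(OC(C)=O)[C@H](O[Si](CC)(CC)CC)/C=C(C)/[C@H]1O[Si](C(C)C)(C(C)C)C(C)C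
F15 | step 14 | (3S,6R)-6-(triethylsilyloxy)-3-(triisopropylsilyloxy)-11,12,13-trinorgermacra-1(10)E,4E-dien-7-ol | C1/C=C(C)/CCC(O)[C@H](O[Si](CC)(CC)CC)/C=C(C)/[C@H]1O[Si](C(C)C)(C(C)C)C(C)C
F16 | step 14 | (3S,6R)-6-(triethylsilyloxy)-3-(triisopropylsilyloxy)-11,12,13-trinorgermacra-1(10)E,4E-dien-7-one | C1/C=C(C)/CCC(=O)[C@H](O[Si](CC)(CC)CC)/C=C(C)/[C@H]1O[Si](C(C)C)(C(C)C)C(C)C
F0 | step 20 | none | none
A1 | alternative 1 | cis-fused gem-dibromocyclopropane on the nine-membered ring (CBr2 as C4 bridging C3 and C5; C1/C10 acetonide; C13 acetate; 12,6-olide) | CC(=O)OCC1=C2CC[C@@]3(C)OC(C)(C)O[C@H]3C[C@@H]4C(Br)(Br)[C@@H]4[C@H]2OC1=O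
A2 | alternative 1 | ten-membered 3-acetoxy-4-bromo-4-ene, ring-trans (formally 4Z), C1/C10 acetonide | CC(=O)OCC1=C2CC[C@@]3(C)OC(C)(C)O[C@H]3C[C@H](OC(C)=O)/C(Br)=C/[C@H]2OC1=O
A3 | alternative 2 | seco tetronate triflate with terminal C8=C9 alkene (C3 and C13 as TBS ethers) | C=C/C(C)=C/C[C@H](O[Si](C)(C)C(C)(C)C)/C(C)=C/[C@H]1OC(=O)C(CO[Si](C)(C)C(C)(C)C)=C1OS(=O)(=O)C(F)(F)F
A4 | alternative 2 | (3S,6R)-3,13-bis(tert-butyldimethylsilyloxy)germacra-1(10)E,4E,7(11)-trien-12,6-olide | CC(C)(C)[Si](C)(C)OCC1=C2CC/C(C)=C/C[C@H](O[Si](C)(C)C(C)(C)C)/C(C)=C/[C@H]2OC1=O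
A5 | alternative 3 | trans-fused 3,13-diacetoxyeudesma-1,3,7(11)-trien-12,6-olide (5α-H, 10β-methyl) | CC(=O)OCC1=C2CC[C@@]3(C)C=CC(OC(C)=O)=C(C)[C@@H]3[C@H]2OC1=O
A6 | alternative 3 | 3,13-diacetoxygermacra-1(10),2,4,7(11)-tetraen-12,6-olide (1(10)E, ring-cis C2=C3, 4E) | CC(=O)OCC1=C2CC/C(C)=C/C=C(/OC(C)=O)C(/C)=C/[C@H]2OC1=O
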